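## Structural features

The target 14 is a dihydrochalcone. Its ring A is fused to a 2,2-dimethyl-2H-pyran, so ring A and the pyran together form a 2H-chromene, and a C(=O)–CH2–CH2 chain joins C6 of the chromene to the para-hydroxyphenyl ring B. Ring A is a resorcinol at heart: the pyran oxygen O1 on C8a and the free hydroxyl on C7 are meta to each other, the 3-methylbut-2-enyl (prenyl) group sits on C8 between them, the ketone sits on C6 ortho to the 7-OH, C4 of the pyran is bound to C4a, and C5 carries the only hydrogen of ring A. There is no stereocentre and no double-bond geometry to control, so the problem is purely one of regiochemistry on a pentasubstituted benzene. Two isoprenoid units must be told apart, one closed to the pyran through O1 and one left open at C8 beside a free phenol. The fragile groups are the trisubstituted prenyl alkene ortho to a phenol (acid closes it to a chroman, oxidants and electrophiles attack it), the styrene-like C3=C4 alkene of the chromene, and the two phenols. The saturated CH2CH2 link is the hidden difficulty, because making it by hydrogenating a chalcone would put both other alkenes at risk. The key step exploits the ortho relation between the 7-OH and the carbonyl carbon on C6: in a salicylaldehyde the phenol guides rhodium into the formyl C–H bond, and the ketone then forms directly, at its final oxidation level, by addition across the vinyl group of a ring B styrene.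

## Logic of the disconnections

14 ⇒ 13. Only the O–C(=O) bond of an ester on the ring B oxygen is cut. The ring B phenol is masked because the free vinylphenol polymerises easily and would offer rhodium a second phenoxide. Nothing is gained in skeleton, but the alkene partner becomes a commercial compound. The forward step must be a transesterification mild enough to leave the salicyl ketone and both alkenes alone.

13 ⇒ 11 + 12. The bond between the ketone carbon on C6 and the adjacent CH2 is cut. This is the only bond joining the two halves, and cutting it here leaves the carbonyl carbon on ring A as a formyl group ortho to the 7-OH. The gain is full convergence: a chromene aldehyde and a one-ring styrene. The forward step must add the formyl C–H across the vinyl group with the acyl carbon on the terminal carbon, and must ignore the chromene and prenyl alkenes.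

11 ⇒ 9. The C6–CHO bond is cut. In 9 the 7-OH has one free ortho position only, because C8 is occupied, so a phenol-directed ortho-formylation can go to C6 alone. The forward step must be non-acidic and non-oxidising.

9 ⇒ 6 + 7. The O1–C2 and C4–C4a bonds of the pyran are cut, removing the whole ring in one operation. Compound 6 is symmetric, so a single annulation has only one possible regiochemical outcome, and the prenyl group already in place blocks the position between the two oxygens. The forward step must stop after one annulation.

6 ⇒ 5 ⇒ 2 + 3 (through 4). The bond from the ring carbon between the two oxygens to the prenyl CH2 is cut. That carbon is the one position of a resorcinol that electrophilic substitution does not favour, but it is the position that double oxygen-directed lithiation picks out. The acetal groups of 2 therefore serve as both protecting and directing groups. The forward sequence must couple at the primary carbon of 3 and then remove the acetals without letting acid close the prenyl group onto a phenol.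

2 ⇒ 1. The two O–CH2 bonds of the acetals are cut, leading back to the parent diphenol, a bulk chemical.

## Other disconnections considered

Alternative 1: Ring A itself is cut across C6–C7 and C4a–C5. The forward key step is a [4+2] benzannulation of the acetoacetate-derived diene 1-methoxy-2-(3-methylbut-2-enyl)-1,3-bis(trimethylsilyloxy)buta-1,3-diene A2 with the terminal ynone 5-[4-(tert-butyldimethylsilyloxy)phenyl]pent-1-yn-3-one A3. Aromatisation by loss of methanol would give 1-[2,4-dihydroxy-3-(3-methylbut-2-enyl)phenyl]-3-[4-(tert-butyldimethylsilyloxy)phenyl]propan-1-one A1.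
- In its favour: the oxygen pattern, the prenyl position and the acyl position are fixed by how the ring is built, not by aromatic substitution, and the saturated chain arrives inside A3 with no reduction. On these points of structure it is the better plan, since neither a directed formylation nor a ligand-controlled insertion is needed.
- Against it: A2 is a tetrasubstituted, moisture-sensitive diene whose 2-substituent disfavours the reactive s-cis form. Terminal ynones invite conjugate addition without ring closure and polymerisation. A1 still lacks the pyran ring, which would have to be annulated with 7 onto an acyl-deactivated resorcinol before desilylation.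
- Mechanism: a polar cycloaddition or Mukaiyama–Michael/acylation cascade needs no metal and is the equal of the chosen plan in forming no stereocentre.
- Step economy: A2 and A3 each need about three steps, followed by annulation, pyran formation and deprotection. The total is clearly higher than for the chosen plan, though the longest linear sequence is about the same.

Alternative 2: The O1–C2 bond of the pyran is cut. The precursor is 1-[2,4-dihydroxy-5-(3-methylbut-2-enyl)-3-(prop-2-enyl)phenyl]-3-[4-(tert-butyldimethylsilyloxy)phenyl]propan-1-one A5. Anodic oxidation with the quinone DDQ as catalytic mediator would give 1-[7-hydroxy-2,2-dimethyl-8-(prop-2-enyl)-2H-chromen-6-yl]-3-[4-(tert-butyldimethylsilyloxy)phenyl]propan-1-one A4. The allyl group would then be converted to prenyl by cross-metathesis (second-generation Grubbs catalyst) and the silyl group removed.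
- In its favour: it answers the central question of the structure, how to cyclise one isoprenoid unit and keep the other open. Hydride abstraction by the quinone needs the dimethyl-substituted allyl terminus, and the prenyl group at the future C4a has only one neighbouring hydroxyl. The certainty of pyran closure is therefore equal to that of the chosen plan. It is better in never exposing a free resorcinol to an enal, and in carrying the ketone chain from an early acylation.
- Against it: A5 is a hexasubstituted benzene needing two separate regiocontrolled C-allylations. The electron-rich phenol and the chromene product may be oxidised directly at the anode. The later metathesis must spare the chromene alkene and avoid migration of the allyl double bond.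
- Mechanism: mediated electron transfer is as catalytic as the rhodium step but formally removes two hydrogens, where hydroacylation is fully atom-economic.
- Step economy: two steps follow its key step against one, and the route to A5 is longer. The chosen plan is shorter.

Alternative 3: The bond from C8 to the prenyl CH2 is cut. The parent phenol 1-(7-hydroxy-2,2-dimethyl-2H-chromen-6-yl)-3-[4-(tert-butyldimethylsilyloxy)phenyl]propan-1-one A8 would be converted to its tertiary allyl ether 1-[2,2-dimethyl-7-(2-methylbut-3-en-2-yloxy)-2H-chromen-6-yl]-3-[4-(tert-butyldimethylsilyloxy)phenyl]propan-1-one A7. Heating A7 would bring about an aromatic Claisen rearrangement to 1-[7-hydroxy-2,2-dimethyl-8-(3-methylbut-2-enyl)-2H-chromen-6-yl]-3-[4-(tert-butyldimethylsilyloxy)phenyl]propan-1-one A6, and desilylation would give 14.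
- In its favour: the [3,3] shift is intramolecular and can end only at C8, because C6 is acylated. It turns the tertiary ether into the normal prenyl group and needs neither metal nor acid. In predictability of the key step it is better than the chosen plan, whose insertion regiochemistry depends on the ligand. It is equal in forming one C–C bond and no ring.
- Against it: A7 requires O-alkylation of a chelated, weakly nucleophilic phenol with a tertiary electrophile and then a semi-hydrogenation beside the chromene alkene. Tertiary allyl aryl ethers ionise easily on heating. A8 is not simple to reach, since annulation of a 4-acylresorcinol prefers the angular chromene.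
- Step economy: the prenyl group costs three operations (alkylation, semi-reduction, rearrangement) against one directed metalation in the chosen plan, which is also more convergent.

Key step: step 6

Remark: the target has no stereocentre, so no SMILES string carries a stereodescriptor. The commercial vinylarene 12 is assumed to be freed from its phenolic stabiliser (short plug of basic alumina) before the rhodium step.

## Route

Step 1
Reactants: 1 resorcinol
Product: 2 1,3-bis(methoxymethoxy)benzene
Conditions: NaH, MOMCl, DMF, 0 °C → rt
Reagents that add atoms: chloromethyl methyl ether, COCCl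
Why: Williamson-type O-alkylation of the bis-phenoxide; the methoxymethyl ethers protect both phenols and are strong ortho-directing groups for the next step.

Step 2
Reactants: 2 1,3-bis(methoxymethoxy)benzene; 3 1-bromo-3-methylbut-2-ene
Product: 5 1,3-bis(methoxymethoxy)-2-(3-methylbut-2-enyl)benzene, via aryllithium 4 (not isolated)
Conditions: n-BuLi, THF, 0 °C; then CuI (10 mol%), 3, −78 °C → rt
Reagents that add atoms: none
Why: Directed ortho-metalation: the hydrogen flanked by two coordinating acetal oxygens is removed selectively to give 4. Copper catalysis should steer the allylic substitution to the primary carbon of 3 (SN2, not SN2'), so the 3-methylbut-2-enyl connectivity is kept.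

Step 3
Reactants: 5 1,3-bis(methoxymethoxy)-2-(3-methylbut-2-enyl)benzene
Product: 6 2-(3-methylbut-2-enyl)benzene-1,3-diol
Conditions: p-TsOH·H2O (10 mol%), MeOH, rt → 40 °C, stopped at full conversion
Reagents that add atoms: none
Why: Acid-catalysed transacetalisation to methanol frees both phenols. With catalytic acid and low temperature, acetal exchange should outrun Markovnikov addition of a phenol across the prenyl alkene.

Step 4
Reactants: 6 2-(3-methylbut-2-enyl)benzene-1,3-diol; 7 3-methylbut-2-enal
Product: 9 2,2-dimethyl-8-(3-methylbut-2-enyl)-2H-chromen-7-ol, via ortho-quinone methide 8 (not isolated)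
Conditions: 7 (1.1 equiv, slow addition), ethylenediammonium diacetate (20 mol%), xylene, 140 °C
Reagents that add atoms: none
Why: Formal [3+3] chromene annulation: amine-catalysed Knoevenagel-type condensation at a ring carbon ortho to one hydroxyl and para to the other, dehydration to 8, then oxa-6π-electrocyclisation. The two reactive positions of 6 are equivalent and the third is blocked, so one regioisomer results, and limiting 7 holds back a second annulation.

Step 5
Reactants: 9 2,2-dimethyl-8-(3-methylbut-2-enyl)-2H-chromen-7-ol
Product: 11 7-hydroxy-2,2-dimethyl-8-(3-methylbut-2-enyl)-2H-chromene-6-carbaldehyde, via chloromagnesium hydroxymethyl phenoxide 10 (not isolated)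
Conditions: MgCl2, Et3N, (CH2O)n, MeCN, reflux; cold 1 M HCl work-up
Reagents that add atoms: paraformaldehyde (as formaldehyde), C=O
Why: Magnesium-mediated ortho-formylation (Casnati–Skattebøl reaction): the magnesium phenoxide delivers formaldehyde to the ortho carbon within a chelate, and the benzylic alkoxide 10 is oxidised by a second formaldehyde through an Oppenauer-type hydride transfer. C8 is blocked, so only C6 can react, and the basic, non-oxidising medium leaves both alkenes alone.

Step 6
Reactants: 11 7-hydroxy-2,2-dimethyl-8-(3-methylbut-2-enyl)-2H-chromene-6-carbaldehyde; 12 4-ethenylphenyl acetate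
Product: 13 4-{3-[7-hydroxy-2,2-dimethyl-8-(3-methylbut-2-enyl)-2H-chromen-6-yl]-3-oxopropyl}phenyl acetate
Conditions: [Rh(cod)Cl]2 (2.5 mol%), rac-BINOL-derived N,N-diisopropylphosphoramidite (6 mol%), K3PO4 (10 mol%), 12 (2 equiv), THF, 60 °C, argon
Reagents that add atoms: none
Why: The reaction type is the known chelation-assisted rhodium-catalysed intermolecular hydroacylation of terminal alkenes by salicylaldehydes. The 7-phenoxide of 11, formed by the catalytic phosphate, binds monovalent rhodium and delivers it into the neighbouring formyl C–H bond, giving a five-membered O,C-chelated acyl hydride of trivalent rhodium; decarbonylation is held back because loss of CO would need a strained four-membered aryl chelate. The vinyl group of 12 then coordinates and inserts into Rh–H, and C–C reductive elimination forms the C(=O)–CH2 bond and returns monovalent rhodium. No ring is closed and no stereocentre is created, since the ketone carbon and both new methylene carbons are achiral. The selectivity needed is linear over branched: hydride insertion is reversible, so the outcome is set at reductive elimination, where the hindered phosphoramidite and the crowded chelate (the C8 prenyl group lies beside the oxygen donor) should disfavour the secondary benzylic alkyl, and this is the point that ligand choice must secure. Chemoselectivity among the three alkenes follows from substitution: only the monosubstituted vinyl group of 12 binds and inserts readily, while the cis-disubstituted chromene alkene next to a quaternary carbon and the trisubstituted prenyl alkene are poor ligands, and both are attached meta to C6 so neither can reach the acyl rhodium centre intramolecularly. The aryl acetate should stay in place because base is catalytic and acetyl transfer to the more acidic, hydrogen-bonded salicyl phenol is uphill. The ketone thus arrives at its final oxidation level, and no hydrogenation is ever needed.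

Step 7
Reactants: 13 4-{3-[7-hydroxy-2,2-dimethyl-8-(3-methylbut-2-enyl)-2H-chromen-6-yl]-3-oxopropyl}phenyl acetate
Product: 14 1-[7-hydroxy-2,2-dimethyl-8-(3-methylbut-2-enyl)-2H-chromen-6-yl]-3-(4-hydroxyphenyl)propan-1-one
Conditions: K2CO3 (0.3 equiv), MeOH, 0 °C → rt; aq. NH4Cl
Reagents that add atoms: none
Why: Base-catalysed methanolysis (Zemplén-type transesterification) of the aryl acetate; aryl esters cleave fast under these conditions, while the salicyl ketone, the chromene and the prenyl group are inert to methanolic carbonate.

## Compound list

1 | resorcinol (benzene-1,3-diol) | Oc1cccc(O)c1 | starting material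
2 | 1,3-bis(methoxymethoxy)benzene | COCOc1cccc(OCOC)c1 | intermediate
3 | 1-bromo-3-methylbut-2-ene (prenyl bromide) | CC(C)=CCBr | starting material
4 | [2,6-bis(methoxymethoxy)phenyl]lithium (not isolated) | [Li]c1c(OCOC)cccc1OCOC | intermediate
5 | 1,3-bis(methoxymethoxy)-2-(3-methylbut-2-enyl)benzene | COCOc1cccc(OCOC)c1CC=C(C)C | intermediate
6 | 2-(3-methylbut-2-enyl)benzene-1,3-diol | CC(C)=CCc1c(O)cccc1O | intermediate
7 | 3-methylbut-2-enal | CC(C)=CC=O | starting material
8 | 3-hydroxy-2-(3-methylbut-2-enyl)-6-(3-methylbut-2-enylidene)cyclohexa-2,4-dien-1-one (ortho-quinone methide, not isolated) | CC(C)=CCC1=C(O)C=CC(=CC=C(C)C)C1=O | intermediate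
9 | 2,2-dimethyl-8-(3-methylbut-2-enyl)-2H-chromen-7-ol | CC(C)=CCc1c(O)ccc2c1OC(C)(C)C=C2 | intermediate
10 | chloromagnesium 6-(hydroxymethyl)-2,2-dimethyl-8-(3-methylbut-2-enyl)-2H-chromen-7-olate (not isolated) | CC(C)=CCc1c([O-])c(CO)cc2c1OC(C)(C)C=C2.[Mg+2].[Cl-] | intermediate
11 | 7-hydroxy-2,2-dimethyl-8-(3-methylbut-2-enyl)-2H-chromene-6-carbaldehyde | CC(C)=CCc1c(O)c(C=O)cc2c1OC(C)(C)C=C2 | intermediate
12 | 4-ethenylphenyl acetate | C=Cc1ccc(OC(C)=O)cc1 | starting material
13 | 4-{3-[7-hydroxy-2,2-dimethyl-8-(3-methylbut-2-enyl)-2H-chromen-6-yl]-3-oxopropyl}phenyl acetate | CC(C)=CCc1c(O)c(C(=O)CCc2ccc(OC(C)=O)cc2)cc2c1OC(C)(C)C=C2 | intermediate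
14 | 1-[7-hydroxy-2,2-dimethyl-8-(3-methylbut-2-enyl)-2H-chromen-6-yl]-3-(4-hydroxyphenyl)propan-1-one | CC(C)=CCc1c(O)c(C(=O)CCc2ccc(O)cc2)cc2c1OC(C)(C)C=C2 | target

## Step count and least certain steps

Total step count: 7. Longest linear sequence: 7 steps (1 → 14; compounds 3, 7 and 12 are bought).

Step 6 (key step). The most likely failure is insertion of the vinylarene in the opposite sense, with rhodium on the benzylic carbon, where the alkyl is stabilised by the arene; this would place the acyl group on the internal carbon. A second risk is slow turnover, because the prenyl group beside the phenoxide crowds the chelate and lets decarbonylation compete.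
Fallback, from 11 to 14: the same C(=O)–CH2 bond is made by carbonyl addition and oxidation in place of C–H activation.
- Commercial 4-(2-bromoethyl)phenol is silylated (TIPSCl, imidazole, DMF) to [4-(2-bromoethyl)phenoxy]tri(propan-2-yl)silane F1.
- Magnesium in THF converts it to the Grignard reagent bromo{2-[4-(triisopropylsilyloxy)phenyl]ethyl}magnesium F2.
- Addition of F2 (2.2 equiv, the first equivalent taking the phenol proton) to 11 at −20 → 0 °C should give racemic 1-[7-hydroxy-2,2-dimethyl-8-(3-methylbut-2-enyl)-2H-chromen-6-yl]-3-[4-(triisopropylsilyloxy)phenyl]propan-1-ol F3.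
- Activated MnO2 in CH2Cl2 oxidises the benzylic alcohol, without touching the alkenes, to 1-[7-hydroxy-2,2-dimethyl-8-(3-methylbut-2-enyl)-2H-chromen-6-yl]-3-[4-(triisopropylsilyloxy)phenyl]propan-1-one F4.
- TBAF buffered with acetic acid (THF, 0 °C) removes the silyl group and gives 14.

Step 3. The risk is acid-catalysed addition of a freed phenol across the prenyl double bond (closure to a chroman) competing with acetal cleavage; both hydroxyls flank the prenyl group, so this is the most acid-sensitive intermediate of the route.
Fallback, from 1 to 6: the directing groups are changed to ones removed without acid.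
- Compound 1 with diethylcarbamoyl chloride (K2CO3, MeCN, reflux) gives 1,3-phenylene bis(N,N-diethylcarbamate) F5.
- s-BuLi/TMEDA in THF at −78 °C lithiates between the carbamates to give [2,6-bis(diethylcarbamoyloxy)phenyl]lithium F6, kept cold to avoid the anionic Fries shift.
- Alkylation with 3 (CuI catalysis, −78 °C) gives 2-(3-methylbut-2-enyl)-1,3-phenylene bis(N,N-diethylcarbamate) F7.
- LiAlH4 in THF cleaves both carbamates reductively and gives 6 after a buffered work-up.

Step 4. The risk is over-reaction: a second condensation and electrocyclisation at C6 of the product, which is still an activated phenol, or thermal oligomerisation of the enal before it is consumed.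
Fallback, from 6 to 9: the pyran is built by a propargyl ether rearrangement in place of the enal condensation.
- Mono-O-alkylation of 6 (used in excess and recycled) with 3-chloro-3-methylbut-1-yne (K2CO3, KI, CuI cat., acetone, reflux) gives 3-(2-methylbut-3-yn-2-yloxy)-2-(3-methylbut-2-enyl)phenol F8.
- Heating in N,N-diethylaniline at about 140 °C should convert F8 to 9 by propargyl Claisen rearrangement to the only free ortho carbon, 1,5-hydrogen shift and oxa-6π ring closure.

Step 5. The risk is incomplete formylation of a phenol crowded by the C8 prenyl group, or condensation of the hydroxymethyl intermediate with a second electron-rich arene before it is oxidised.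
Fallback, from 9 to 11: hydroxymethylation and oxidation are separated on a boron template.
- Compound 9 with phenylboronic acid and paraformaldehyde (cat. propionic acid, toluene, reflux, water removal) should give the cyclic boronate 8,8-dimethyl-10-(3-methylbut-2-enyl)-2-phenyl-4H,8H-pyrano[3,2-g][1,3,2]benzodioxaborinine F9.
- Exchange with propane-1,3-diol frees 6-(hydroxymethyl)-2,2-dimethyl-8-(3-methylbut-2-enyl)-2H-chromen-7-ol F10.
- Activated MnO2 in CH2Cl2 oxidises the benzylic alcohol to 11.

## Further compounds

F1 | step 6 | [4-(2-bromoethyl)phenoxy]tri(propan-2-yl)silane | BrCCc1ccc(O[Si](C(C)C)(C(C)C)C(C)C)cc1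
F2 | step 6 | bromo{2-[4-(triisopropylsilyloxy)phenyl]ethyl}magnesium | Br[Mg]CCc1ccc(O[Si](C(C)C)(C(C)C)C(C)C)cc1
F3 | step 6 | 1-[7-hydroxy-2,2-dimethyl-8-(3-methylbut-2-enyl)-2H-chromen-6-yl]-3-[4-(triisopropylsilyloxy)phenyl]propan-1-ol (racemic) | CC(C)=CCc1c(O)c(C(O)CCc2ccc(O[Si](C(C)C)(C(C)C)C(C)C)cc2)cc2c1OC(C)(C)C=C2
F4 | step 6 | 1-[7-hydroxy-2,2-dimethyl-8-(3-methylbut-2-enyl)-2H-chromen-6-yl]-3-[4-(triisopropylsilyloxy)phenyl]propan-1-one | CC(C)=CCc1c(O)c(C(=O)CCc2ccc(O[Si](C(C)C)(C(C)C)C(C)C)cc2)cc2c1OC(C)(C)C=C2
F5 | step 3 | 1,3-phenylene bis(N,N-diethylcarbamate) | CCN(CC)C(=O)Oc1cccc(OC(=O)N(CC)CC)c1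
F6 | step 3 | [2,6-bis(diethylcarbamoyloxy)phenyl]lithium | [Li]c1c(OC(=O)N(CC)CC)cccc1OC(=O)N(CC)CC
F7 | step 3 | 2-(3-methylbut-2-enyl)-1,3-phenylene bis(N,N-diethylcarbamate) | CCN(CC)C(=O)Oc1cccc(OC(=O)N(CC)CC)c1CC=C(C)C
F8 | step 4 | 3-(2-methylbut-3-yn-2-yloxy)-2-(3-methylbut-2-enyl)phenol | C#CC(C)(C)Oc1cccc(O)c1CC=C(C)C
F9 | step 5 | 8,8-dimethyl-10-(3-methylbut-2-enyl)-2-phenyl-4H,8H-pyrano[3,2-g][1,3,2]benzodioxaborinine | CC(C)=CCc1c2OB(c3ccccc3)OCc2cc2c1OC(C)(C)C=C2
F10 | step 5 | 6-(hydroxymethyl)-2,2-dimethyl-8-(3-methylbut-2-enyl)-2H-chromen-7-ol | CC(C)=CCc1c(O)c(CO)cc2c1OC(C)(C)C=C2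
A1 | alternative 1 | 1-[2,4-dihydroxy-3-(3-methylbut-2-enyl)phenyl]-3-[4-(tert-butyldimethylsilyloxy)phenyl]propan-1-one | CC(C)=CCc1c(O)ccc(C(=O)CCc2ccc(O[Si](C)(C)C(C)(C)C)cc2)c1O
A2 | alternative 1 | 1-methoxy-2-(3-methylbut-2-enyl)-1,3-bis(trimethylsilyloxy)buta-1,3-diene | C=C(O[Si](C)(C)C)C(CC=C(C)C)=C(OC)O[Si](C)(C)C
A3 | alternative 1 | 5-[4-(tert-butyldimethylsilyloxy)phenyl]pent-1-yn-3-one | C#CC(=O)CCc1ccc(O[Si](C)(C)C(C)(C)C)cc1
A4 | alternative 2 | 1-[7-hydroxy-2,2-dimethyl-8-(prop-2-enyl)-2H-chromen-6-yl]-3-[4-(tert-butyldimethylsilyloxy)phenyl]propan-1-one | C=CCc1c(O)c(C(=O)CCc2ccc(O[Si](C)(C)C(C)(C)C)cc2)cc2c1OC(C)(C)C=C2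
A5 | alternative 2 | 1-[2,4-dihydroxy-5-(3-methylbut-2-enyl)-3-(prop-2-enyl)phenyl]-3-[4-(tert-butyldimethylsilyloxy)phenyl]propan-1-one | C=CCc1c(O)c(CC=C(C)C)cc(C(=O)CCc2ccc(O[Si](C)(C)C(C)(C)C)cc2)c1O
A6 | alternative 3 | 1-[7-hydroxy-2,2-dimethyl-8-(3-methylbut-2-enyl)-2H-chromen-6-yl]-3-[4-(tert-butyldimethylsilyloxy)phenyl]propan-1-one | CC(C)=CCc1c(O)c(C(=O)CCc2ccc(O[Si](C)(C)C(C)(C)C)cc2)cc2c1OC(C)(C)C=C2
A7 | alternative 3 | 1-[2,2-dimethyl-7-(2-methylbut-3-en-2-yloxy)-2H-chromen-6-yl]-3-[4-(tert-butyldimethylsilyloxy)phenyl]propan-1-one | C=CC(C)(C)Oc1cc2OC(C)(C)C=Cc2cc1C(=O)CCc1ccc(O[Si](C)(C)C(C)(C)C)cc1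
A8 | alternative 3 | 1-(7-hydroxy-2,2-dimethyl-2H-chromen-6-yl)-3-[4-(tert-butyldimethylsilyloxy)phenyl]propan-1-one | CC1(C)C=Cc2cc(C(=O)CCc3ccc(O[Si](C)(C)C(C)(C)C)cc3)c(O)cc2O1
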